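**Retrosynthetic overview**
1. Both lactones close in the last operation from an acyclic C20 hydroxy bis(alkenyl iodide), two CO and a stannylmethyl phosphonoacetate. Ring A forms by carbonylative lactonisation of the (Z)-iodoalkene/homoallylic alcohol. Ring B forms by carbonylative Stille coupling of the dienyl iodide, then intramolecular HWE in the same flask. Ring A closes first, ring B directly after.
2. The dienyl iodide comes from the enal (Takai olefination), and the enal from the primary allylic alcohol.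
3. The (Z)-iodoalkene comes from the internal alkyne by hydroxyl-directed trans-hydrostannation and tin–iodine exchange. This fixes the Z-alkylidene geometry of ring A.
4. The alkyne comes from the acetylide of (R)-6-methylhept-5-en-1-yn-4-ol and a C11 homoallylic iodide. The carbinol, the only stereocentre, is made from prenal and an allenylboronate with a chiral phosphoric acid.
5. The C11 iodide comes from geranyl acetate (SeO2, Wittig methylenation, hydroboration–iodination), which supplies both E-trisubstituted alkenes.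

Assumption: the (R)-configured phosphoric acid gives the (R)-carbinol with prenal, as it does with other enals and aryl aldehydes; if the sense is opposite, its enantiomer is used.

**Step 1**
Reactants: 1 3-methylbut-2-enal (prenal); 2 allenylboronic acid pinacol ester
Product: 4 (R)-6-methylhept-5-en-1-yn-4-ol, via O-pinacolboryl ether 3 (not isolated)
Conditions: (R)-3,3'-bis(2,4,6-triisopropylphenyl)-1,1'-binaphthyl-2,2'-diyl hydrogen phosphate (5 mol %), 4 Å MS, toluene, −20 °C; aq. work-up
Reagents that add atoms: none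
Why: Chiral-phosphoric-acid-catalysed allenylboration (asymmetric carbonyl propargylation): the boronate adds 1,2 through a closed six-membered SE2' transition state in which the acid hydrogen-bonds a boronate oxygen and the formyl hydrogen, so one aldehyde face is open and C4 is set as R.

**Step 2**
Reactants: 5 geranyl acetate
Product: 7 (2E,6E)-3,7-dimethyl-8-oxoocta-2,6-dien-1-yl acetate, via allylic alcohol 6 (not isolated)
Conditions: SeO2 (1.1 equiv), 1,4-dioxane/EtOH, 80 °C
Reagents that add atoms: selenium dioxide, O=[Se]=O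
Why: Riley allylic oxidation (ene reaction, then [2,3]-shift) attacks the electron-rich terminal alkene at its E-methyl group and carries alcohol 6 on to the E-enal, while the acetate-deactivated 2,3-alkene is left alone.

**Step 3**
Reactants: 7 (2E,6E)-3,7-dimethyl-8-oxoocta-2,6-dien-1-yl acetate
Product: 8 (2E,6E)-3,7-dimethylnona-2,6,8-trien-1-yl acetate
Conditions: Ph3PCH3Br (1.15 equiv), KOtBu (1.1 equiv), THF, 0 °C; then 7, −78 → 0 °C
Reagents that add atoms: methyltriphenylphosphonium bromide, C[P+](c1ccccc1)(c1ccccc1)c1ccccc1.[Br-]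
Why: Wittig methylenation of the unhindered enal is fast at low temperature, so the acetate and both E-alkenes survive.

**Step 4**
Reactants: 8 (2E,6E)-3,7-dimethylnona-2,6,8-trien-1-yl acetate
Product: 10 (2E,6E)-9-iodo-3,7-dimethylnona-2,6-dien-1-ol, via B-alkyl-9-BBN adduct 9 (not isolated)
Conditions: 9-BBN-H (1.05 equiv), THF, 0 °C → rt; then I2 (1.1 equiv), NaOMe (3 equiv), MeOH, 0 °C
Reagents that add atoms: iodine, [I][I]
Why: Bulky 9-BBN-H hydroborates only the monosubstituted vinyl terminus (anti-Markovnikov), base-induced iodinolysis of the primary B–C bond gives the iodide, and the methoxide removes the acetate by transesterification in the same flask.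

**Step 5**
Reactants: 4 (R)-6-methylhept-5-en-1-yn-4-ol; 10 (2E,6E)-9-iodo-3,7-dimethylnona-2,6-dien-1-ol
Product: 14 (2E,6E,13R)-3,7,15-trimethylhexadeca-2,6,14-trien-10-yne-1,13-diol, via dilithio alkynol 11 (not isolated), via lithium alkoxide 12 (not isolated), via dilithium dialkoxide 13 (not isolated)
Conditions: 4: nBuLi (2.05 equiv), THF, −78 → 0 °C; 10: LiN(SiMe3)2 (1.0 equiv), THF, −78 °C; mix, DMPU, −20 °C → rt; H2O
Reagents that add atoms: none
Why: SN2 alkylation of a lithium acetylide by a primary iodide; both hydroxyls are masked as lithium alkoxides, the stereocentre is not involved, and low temperature plus DMPU favour substitution over E2.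

**Step 6**
Reactants: 14 (2E,6E,13R)-3,7,15-trimethylhexadeca-2,6,14-trien-10-yne-1,13-diol
Product: 16 (2E,6E,10Z,13R)-11-iodo-3,7,15-trimethylhexadeca-2,6,10,14-tetraene-1,13-diol, via alkenylstannane 15 (not isolated)
Conditions: [(C5Me5)RuCl]4 (1.5 mol %), Bu3SnH (1.1 equiv, slow addition), CH2Cl2, rt; then I2 (1.1 equiv), 0 °C
Reagents that add atoms: iodine, [I][I]
Why: Hydroxyl-directed ruthenium-catalysed trans-hydrostannation: the OH···Cl–Ru hydrogen bond steers tin to the alkyne carbon nearer the carbinol and hydrogen adds anti, so chain and tin are cis, and tin–iodine exchange with retention gives the 10Z iodide.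

**Step 7**
Reactants: 16 (2E,6E,10Z,13R)-11-iodo-3,7,15-trimethylhexadeca-2,6,10,14-tetraene-1,13-diol
Product: 17 (2E,6E,10Z,13R)-13-hydroxy-11-iodo-3,7,15-trimethylhexadeca-2,6,10,14-tetraenal
Conditions: 2,2,6,6-tetramethylpiperidin-1-oxyl (10 mol %), PhI(OAc)2 (1.1 equiv), CH2Cl2, rt
Reagents that add atoms: none
Why: Oxoammonium (TEMPO) oxidation is selective for the unhindered primary allylic alcohol, stops at the aldehyde, keeps the 2E geometry and leaves the secondary allylic alcohol and the alkenyl iodide untouched.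

**Step 8**
Reactants: 17 (2E,6E,10Z,13R)-13-hydroxy-11-iodo-3,7,15-trimethylhexadeca-2,6,10,14-tetraenal
Product: 18 (4R,6Z,10E,14E,16E)-6,17-diiodo-2,10,14-trimethylheptadeca-2,6,10,14,16-pentaen-4-ol
Conditions: CrCl2 (8 equiv), CHI3 (2.5 equiv), THF/1,4-dioxane (1:6), 0 °C → rt
Reagents that add atoms: iodoform, [I]C([I])[I]
Why: Takai olefination: the geminal dichromium species from iodoform and divalent chromium adds to the aldehyde and eliminates to the E-alkenyl iodide, while the free hydroxyl and the existing alkenyl iodide are inert to CrCl2 without nickel.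

**Step 9**
Reactants: 19 (tributylstannyl)methanol; 20 2-(diethoxyphosphoryl)acetic acid
Product: 21 (tributylstannyl)methyl 2-(diethoxyphosphoryl)acetate
Conditions: DCC (1.1 equiv), 4-(dimethylamino)pyridine (5 mol %), CH2Cl2, 0 °C → rt
Reagents that add atoms: none
Why: Steglich esterification joins the acid and the primary stannyl alcohol under neutral conditions, so no protodestannylation occurs.

**Step 10**
Reactants: 18 (4R,6Z,10E,14E,16E)-6,17-diiodo-2,10,14-trimethylheptadeca-2,6,10,14,16-pentaen-4-ol; 21 (tributylstannyl)methyl 2-(diethoxyphosphoryl)acetate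
Product: 23 (3Z,5R)-3-[(4E,8E,10E)-4,8-dimethyl-11-(5-oxo-2,5-dihydrofuran-3-yl)undeca-4,8,10-trien-1-ylidene]-5-(2-methylprop-1-en-1-yl)dihydrofuran-2(3H)-one, via keto phosphonate lactone 22 (not isolated)
Conditions: Pd2(dba)3 (2.5 mol %), AsPh3 (20 mol %), CuI (10 mol %), K2CO3 (3.5 equiv), 21 (1.3 equiv), CO (1 atm), DMF, 50 °C
Reagents that add atoms: carbon monoxide, [C-]#[O+]
Why: Proposed new method: both C–I bonds add oxidatively to zerovalent palladium and insert CO; the acyl-palladium next to the homoallylic hydroxyl is trapped intramolecularly with retention of the Z geometry and closes ring A (known type: carbonylative lactonisation of halo alcohols), whereas the dienoyl-palladium has no internal nucleophile and is transmetallated by the alpha-acyloxymethyl stannane, whose oxygen-bearing methyl group transfers in preference to butyl (known types: carbonylative Stille coupling, acylation of alpha-oxygenated stannanes), and the resulting alpha-(phosphonoacetoxy) ketone 22 closes ring B under the same carbonate base by intramolecular Horner–Wadsworth–Emmons olefination; weakly nucleophilic AsPh3 avoids Z/E leakage of the alkylidene lactone, and the stereocentre is not touched.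

**Compound list**
1 | 3-methylbut-2-enal (prenal) | CC(C)=CC=O | starting material
2 | allenylboronic acid pinacol ester | C=C=CB1OC(C)(C)C(C)(C)O1 | starting material
3 | O-pinacolboryl ether of (R)-6-methylhept-5-en-1-yn-4-ol | CC(C)=C[C@H](OB1OC(C)(C)C(C)(C)O1)CC#C | intermediate
4 | (R)-6-methylhept-5-en-1-yn-4-ol | CC(C)=C[C@H](O)CC#C | intermediate
5 | geranyl acetate | CC(C)=CCC/C(C)=C/COC(C)=O | starting material
6 | (2E,6E)-8-hydroxy-3,7-dimethylocta-2,6-dien-1-yl acetate | OC/C(C)=C/CC/C(C)=C/COC(C)=O | intermediate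
7 | (2E,6E)-3,7-dimethyl-8-oxoocta-2,6-dien-1-yl acetate | O=C/C(C)=C/CC/C(C)=C/COC(C)=O | intermediate
8 | (2E,6E)-3,7-dimethylnona-2,6,8-trien-1-yl acetate | C=C/C(C)=C/CC/C(C)=C/COC(C)=O | intermediate
9 | (2E,6E)-9-(9-borabicyclo[3.3.1]nonan-9-yl)-3,7-dimethylnona-2,6-dien-1-yl acetate | CC(=O)OC/C=C(C)/CC/C=C(C)/CCB1C2CCCC1CCC2 | intermediate
10 | (2E,6E)-9-iodo-3,7-dimethylnona-2,6-dien-1-ol | ICC/C(C)=C/CC/C(C)=C/CO | intermediate
11 | O,C-dilithio derivative of 4 | CC(C)=C[C@H](O[Li])CC#C[Li] | intermediate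
12 | lithium alkoxide of 10 | ICC/C(C)=C/CC/C(C)=C/CO[Li] | intermediate
13 | dilithium dialkoxide of 14 | CC(C)=C[C@H](O[Li])CC#CCC/C(C)=C/CC/C(C)=C/CO[Li] | intermediate
14 | (2E,6E,13R)-3,7,15-trimethylhexadeca-2,6,14-trien-10-yne-1,13-diol | CC(C)=C[C@H](O)CC#CCC/C(C)=C/CC/C(C)=C/CO | intermediate
15 | (2E,6E,10Z,13R)-3,7,15-trimethyl-11-(tributylstannyl)hexadeca-2,6,10,14-tetraene-1,13-diol | CC(C)=C[C@H](O)C/C([Sn](CCCC)(CCCC)CCCC)=C/CC/C(C)=C/CC/C(C)=C/CO | intermediate
16 | (2E,6E,10Z,13R)-11-iodo-3,7,15-trimethylhexadeca-2,6,10,14-tetraene-1,13-diol | CC(C)=C[C@H](O)C/C([I])=C/CC/C(C)=C/CC/C(C)=C/CO | intermediate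
17 | (2E,6E,10Z,13R)-13-hydroxy-11-iodo-3,7,15-trimethylhexadeca-2,6,10,14-tetraenal | CC(C)=C[C@H](O)C/C([I])=C/CC/C(C)=C/CC/C(C)=C/C=O | intermediate
18 | (4R,6Z,10E,14E,16E)-6,17-diiodo-2,10,14-trimethylheptadeca-2,6,10,14,16-pentaen-4-ol | CC(C)=C[C@H](O)C/C([I])=C/CC/C(C)=C/CC/C(C)=C/C=C/I | intermediate
19 | (tributylstannyl)methanol | OC[Sn](CCCC)(CCCC)CCCC | starting material
20 | 2-(diethoxyphosphoryl)acetic acid | CCOP(=O)(CC(=O)O)OCC | starting material
21 | (tributylstannyl)methyl 2-(diethoxyphosphoryl)acetate | CCOP(=O)(CC(=O)OC[Sn](CCCC)(CCCC)CCCC)OCC | intermediate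
22 | (3E,5E,9E,13Z)-6,10-dimethyl-13-[(5R)-5-(2-methylprop-1-en-1-yl)-2-oxodihydrofuran-3(2H)-ylidene]-2-oxotrideca-3,5,9-trien-1-yl 2-(diethoxyphosphoryl)acetate | CC(C)=C[C@H]1C/C(=C/CC/C(C)=C/CC/C(C)=C/C=C/C(=O)COC(=O)CP(=O)(OCC)OCC)C(=O)O1 | intermediate
23 | (3Z,5R)-3-[(4E,8E,10E)-4,8-dimethyl-11-(5-oxo-2,5-dihydrofuran-3-yl)undeca-4,8,10-trien-1-ylidene]-5-(2-methylprop-1-en-1-yl)dihydrofuran-2(3H)-one | CC(C)=C[C@H]1C/C(=C/CC/C(C)=C/CC/C(C)=C/C=C/C2=CC(=O)OC2)C(=O)O1 | target

**Total step count:** 10.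
**Longest linear sequence:** 8 steps (5 → 7 → 8 → 10 → 14 → 16 → 17 → 18 → 23).

**Three steps most likely to fail**

**Step 10.**
- **Risk:** the dienoyl-palladium may be captured by the phosphonate carbanion, or by the carbinol of a second molecule, faster than by tin. Butyl transfer may also compete.
- **Fallback (sets out from 17, comes back at 23):** the rings are made one after the other and ring B is brought in ready-made.
- Compound 17 alone undergoes halo-alcohol carbonylation (PdCl2(PPh3)2, K2CO3, CO 1 atm, DMF, 40 °C). This gives (2E,6E,10Z)-3,7-dimethyl-10-[(5R)-5-(2-methylprop-1-en-1-yl)-2-oxodihydrofuran-3(2H)-ylidene]deca-2,6-dienal F1.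
- Commercial 4-methylfuran-2(5H)-one is brominated (N-bromosuccinimide, dibenzoyl peroxide cat., PhCF3, reflux) to 4-(bromomethyl)furan-2(5H)-one F2.
- Arbuzov reaction of F2 with P(OEt)3 gives diethyl [(5-oxo-2,5-dihydrofuran-3-yl)methyl]phosphonate F3.
- E-selective HWE olefination of F1 with the lithium salt of F3 (LiN(SiMe3)2, THF, −78 °C) gives 23.

**Step 5.**
- **Risk:** E2 elimination of the homoallylic iodide back to the 1,3-diene under the strongly basic dianion.
- **Fallback (sets out from 4 and 10, comes back at 14):** anion chemistry is abandoned. The neutral partners are joined by a catalytic sp3–sp cross-coupling of alkyl Sonogashira type.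
- Conditions: [(η3-C3H5)PdCl]2, 1,3-bis(1-adamantyl)imidazolium chloride, CuI, Cs2CO3, DMF/Et2O, 45 °C. These tolerate both free hydroxyls.
- New compound: none F0.

**Step 6.**
- **Risk:** incomplete proximal selectivity with a homopropargylic (rather than propargylic) director.
- **Fallback (sets out from 4 and 8, comes back at 16):** the alkyne is avoided altogether.
- Compound 4 is iodinated (N-iodosuccinimide, AgNO3 cat., acetone) to (R)-1-iodo-6-methylhept-5-en-1-yn-4-ol F4.
- Anti-hydrobromination (LiBr, AcOH, Pd(OAc)2 cat.) gives (1Z,4R)-2-bromo-1-iodo-6-methylhepta-1,5-dien-4-ol F5.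
- Only the C–I bond of F5 undergoes B-alkyl Suzuki coupling, with retention, with borane 9 made from 8 (PdCl2(dppf), AsPh3, Cs2CO3, DMF/THF/H2O, rt). This gives (2E,6E,10Z,13R)-11-bromo-13-hydroxy-3,7,15-trimethylhexadeca-2,6,10,14-tetraen-1-yl acetate F6.
- Methanolysis (K2CO3, MeOH) gives (2E,6E,10Z,13R)-11-bromo-3,7,15-trimethylhexadeca-2,6,10,14-tetraene-1,13-diol F7.
- Copper-catalysed halogen exchange with retention (CuI cat., NaI, trans-N,N'-dimethylcyclohexane-1,2-diamine, 1,4-dioxane, 110 °C) returns 16.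

**Further compounds**
F1 | step 10 | (2E,6E,10Z)-3,7-dimethyl-10-[(5R)-5-(2-methylprop-1-en-1-yl)-2-oxodihydrofuran-3(2H)-ylidene]deca-2,6-dienal | CC(C)=C[C@H]1C/C(=C/CC/C(C)=C/CC/C(C)=C/C=O)C(=O)O1
F2 | step 10 | 4-(bromomethyl)furan-2(5H)-one | BrCC1=CC(=O)OC1
F3 | step 10 | diethyl [(5-oxo-2,5-dihydrofuran-3-yl)methyl]phosphonate | CCOP(=O)(CC1=CC(=O)OC1)OCC
F0 | step 5 | none | none
F4 | step 6 | (R)-1-iodo-6-methylhept-5-en-1-yn-4-ol | CC(C)=C[C@H](O)CC#CI
F5 | step 6 | (1Z,4R)-2-bromo-1-iodo-6-methylhepta-1,5-dien-4-ol | CC(C)=C[C@H](O)C/C(Br)=C/I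
F6 | step 6 | (2E,6E,10Z,13R)-11-bromo-13-hydroxy-3,7,15-trimethylhexadeca-2,6,10,14-tetraen-1-yl acetate | CC(C)=C[C@H](O)C/C(Br)=C/CC/C(C)=C/CC/C(C)=C/COC(C)=O
F7 | step 6 | (2E,6E,10Z,13R)-11-bromo-3,7,15-trimethylhexadeca-2,6,10,14-tetraene-1,13-diol | CC(C)=C[C@H](O)C/C(Br)=C/CC/C(C)=C/CC/C(C)=C/CO
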